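**Plan**
- Retrosynthesis: cut C2–C3 of ring C last (opens the flavanone to an α-diazoketone that carries ring B as an aryl benzyl ether on O1), then the C8–CH2 bond (aryl iodide + alkylzinc), then O1–CH2; the C10 chain is traced back to the ring of (R)-limonene.
- Forward: limonene oxide is cleaved at C1–C2, methylenated and decarboxylated to the chain iodide; phloroacetophenone (ring A) is bis-silylated, iodinated at C3 and O-benzylated with the ring B unit; Negishi coupling joins chain and arene; the acetyl group becomes a diazoketone; ring C is closed last; desilylation follows.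
- Enabling feature: C2 is benzylic, bonded to O1 and to the para-oxygenated ring B, so in the open precursor it is an ArO–CH2–Ar' methylene whose hydridic C–H bonds lie 1,6 to C3, with O1 as the fifth atom.
- Stereochemistry: the side-chain centre (R) is C4 of (R)-limonene, carried through untouched; C2 (S) is set by the chiral dirhodium carboxylate in the ring closure.

Key step: step 10

Remark: (4R)-limonene 1,2-oxide is used as the commercial cis/trans mixture (both isomers give the same cleavage product); the sense of induction in step 10 is to be established on the first run.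

**Step 1**
Reactants: 1 (4R)-limonene 1,2-oxide
Product: 3 (3R)-6-oxo-3-(prop-1-en-2-yl)heptanal, via limonene-1,2-diol 2 (not isolated)
Conditions: H5IO6, THF/H2O, 0 °C to rt
Reagents that add atoms: water, O
Why: Acid-promoted hydrolysis of the epoxide to the 1,2-diol followed by periodate glycol cleavage (Malaprade reaction) opens the ring at C1–C2 only and leaves the isopropenyl group and the stereocentre untouched.

**Step 2**
Reactants: 3 (3R)-6-oxo-3-(prop-1-en-2-yl)heptanal
Product: 4 (3R)-6-oxo-3-(prop-1-en-2-yl)heptanoic acid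
Conditions: NaClO2, NaH2PO4, 2-methylbut-2-ene, t-BuOH/H2O, 0 °C to rt
Reagents that add atoms: sodium chlorite, [Na+].[O-]Cl=O
Why: Pinnick oxidation converts the aldehyde to the acid chemoselectively, the excess scavenger alkene protecting the isopropenyl group from hypochlorous acid.

**Step 3**
Reactants: 4 (3R)-6-oxo-3-(prop-1-en-2-yl)heptanoic acid
Product: 5 (3R)-6-methyl-3-(prop-1-en-2-yl)hept-6-enoic acid
Conditions: Ph3PCH3Br (3 equiv), KOtBu, THF, 0 °C to rt
Reagents that add atoms: methyltriphenylphosphonium bromide, C[P+](c1ccccc1)(c1ccccc1)c1ccccc1.[Br-]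
Why: Wittig methylenation with excess ylide converts the ketone while the carboxylate is inert, and the stereocentre is not alpha to any carbonyl and cannot epimerise.

**Step 4**
Reactants: 5 (3R)-6-methyl-3-(prop-1-en-2-yl)hept-6-enoic acid
Product: 7 (3S)-3-(iodomethyl)-2,6-dimethylhepta-1,6-diene, via Barton ester 6 (not isolated)
Conditions: 1-hydroxypyridine-2(1H)-thione, DCC, DMAP (cat.), CH2Cl2, dark, 0 °C to rt; then CHI3 (excess), PhH, hν (tungsten lamp), rt
Reagents that add atoms: iodoform, IC(I)I; 1-hydroxypyridine-2(1H)-thione, On1ccccc1=S (atoms stay only in 6)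
Why: Barton decarboxylative iodination removes the extra carbon as CO2 in a radical chain, and iodine-atom transfer from concentrated iodoform to the primary radical should be much faster than cyclisation onto either alkene, so skeleton and adjacent stereocentre are kept (the descriptor changes to S only through priorities).

**Step 5**
Reactants: 8 2,4,6-trihydroxyacetophenone
Product: 9 1-[2,4-bis(tert-butyldimethylsilyloxy)-6-hydroxyphenyl]ethanone
Conditions: TBSCl (2.1 equiv), imidazole, DMF, 0 °C
Reagents that add atoms: tert-butyldimethylsilyl chloride, CC(C)(C)[Si](C)(C)Cl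
Why: Phenol silylation should stop at the bis-ether because the last ortho-hydroxyl is held in a hydrogen bond to the acetyl carbonyl and is hindered.

**Step 6**
Reactants: 9 1-[2,4-bis(tert-butyldimethylsilyloxy)-6-hydroxyphenyl]ethanone
Product: 10 1-[4,6-bis(tert-butyldimethylsilyloxy)-2-hydroxy-3-iodophenyl]ethanone
Conditions: NIS (1.05 equiv), CH2Cl2, 0 °C to rt
Reagents that add atoms: N-iodosuccinimide, O=C1CCC(=O)N1I
Why: Electrophilic aromatic iodination should go to C3, ortho to the free and strongly activating phenol, because C5 lies between two bulky silyloxy groups.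

**Step 7**
Reactants: 10 1-[4,6-bis(tert-butyldimethylsilyloxy)-2-hydroxy-3-iodophenyl]ethanone; 11 [4-(tert-butyldimethylsilyloxy)phenyl]methanol
Product: 12 1-[4,6-bis(tert-butyldimethylsilyloxy)-3-iodo-2-{[4-(tert-butyldimethylsilyloxy)phenyl]methoxy}phenyl]ethanone
Conditions: PPh3, DIAD, THF, 0 °C to rt
Reagents that add atoms: none
Why: Mitsunobu etherification alkylates the acidic ortho-acyl phenol with the primary benzylic alcohol under neutral conditions that spare the three aryl silyl ethers.

**Step 8**
Reactants: 7 (3S)-3-(iodomethyl)-2,6-dimethylhepta-1,6-diene; 12 aryl iodide from step 7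
Product: 14 1-[4,6-bis(tert-butyldimethylsilyloxy)-3-[(2R)-5-methyl-2-(prop-1-en-2-yl)hex-5-en-1-yl]-2-{[4-(tert-butyldimethylsilyloxy)phenyl]methoxy}phenyl]ethanone, via alkylzinc iodide 13 (not isolated)
Conditions: 7, Zn dust (activated with TMSCl and BrCH2CH2Br, cat.), DMA, 40 °C; then 12, Pd(OAc)2 (cat.), SPhos, THF, 50 °C
Reagents that add atoms: zinc, [Zn] (stays only in 13)
Why: Zinc insertion into the primary iodide and Negishi cross-coupling with a bulky biarylphosphine ligand form the C8–CH2 bond at the di-ortho-substituted aryl iodide, the neutral organozinc tolerating ketone and silyl ethers and leaving the beta stereocentre untouched.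

**Step 9**
Reactants: 14 ketone from step 8
Product: 16 2-diazo-1-[4,6-bis(tert-butyldimethylsilyloxy)-3-[(2R)-5-methyl-2-(prop-1-en-2-yl)hex-5-en-1-yl]-2-{[4-(tert-butyldimethylsilyloxy)phenyl]methoxy}phenyl]ethanone, via trifluoroacetyl diketone 15 (not isolated)
Conditions: LiN(SiMe3)2, THF, −78 °C; CF3CO2CH2CF3; then MsN3, Et3N, H2O, MeCN, rt
Reagents that add atoms: methanesulfonyl azide, CS(=O)(=O)N=[N+]=[N-]; 2,2,2-trifluoroethyl trifluoroacetate, O=C(OCC(F)(F)F)C(F)(F)F (its acyl group stays only in 15)
Why: Detrifluoroacetylative diazo transfer (Regitz type) activates the methyl ketone as its trifluoroacetyl derivative, which accepts the diazo group and loses the activating acyl group as the sulfonamide, giving the terminal diazoketone.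

**Step 10**
Reactants: 16 diazoketone from step 9
Product: 17 (2S)-5,7-bis(tert-butyldimethylsilyloxy)-2-[4-(tert-butyldimethylsilyloxy)phenyl]-8-[(2R)-5-methyl-2-(prop-1-en-2-yl)hex-5-en-1-yl]chroman-4-one
Conditions: Rh2(PTTL)4 (dirhodium tetrakis[N-phthaloyl-tert-leucinate], 1 mol %, the enantiomer that delivers 2S), CH2Cl2, 0 °C, slow addition of 16
Reagents that add atoms: none
Why: The dirhodium carboxylate expels N2 from the diazoketone to give an electrophilic rhodium carbene at C3, which takes a benzylic hydrogen of the O1–CH2 group with hydride-transfer character and forms the C2–C3 bond in the same concerted, asynchronous three-centre event (carbene C–H insertion). The closest known reaction type is the chiral dirhodium carboxylate-catalysed intramolecular C–H insertion of α-diazoketones derived from O-alkylsalicylic acids, which gives chroman-4-ones. Ring C, the only ring closed, forms in the 1,6-insertion mode through a six-membered chair-like transition state made of C3, C4, C4a, C8a, O1 and C2, a 1,5-insertion being impossible because the fifth atom is O1. The new stereocentre C2 is controlled by the catalyst, whose pocket of four N-phthaloyl-tert-leucinate ligands selects one of the two diastereotopic benzylic hydrogens with ring B pseudo-equatorial, so that one enantiomer of the catalyst should give 2S while the remote side-chain centre has no influence. Insertion must outrun oxonium ylide formation at O1 (followed by a [1,2]-benzyl shift), attack on the silyl ether oxygen and attack on the alkenes; this is secured because the C2–H bonds are activated three-fold (alpha to oxygen, benzylic, para to the silyloxy donor of ring B), O1 is a weakly basic aryl ether oxygen flanked by the C8 chain and the acyl group, the oxygen on C5 carries a bulky silyl group without alpha hydrogens, and the alkenes can only be reached through rings of nine or more atoms. Slow addition keeps the diazo concentration low and suppresses carbene dimerisation.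

**Step 11**
Reactants: 17 silylated flavanone from step 10
Product: 18 remangiflavanone A, (2S)-5,7-dihydroxy-2-(4-hydroxyphenyl)-8-[(2R)-5-methyl-2-(prop-1-en-2-yl)hex-5-en-1-yl]chroman-4-one
Conditions: HF·pyridine, pyridine, THF, 0 °C to rt
Reagents that add atoms: none
Why: Buffered fluoride cleaves the three aryl silyl ethers without the base that would open ring C and epimerise C2 and without the strong acid that would cyclise the C7 hydroxyl onto the isopropenyl group.

**Compound list**
1 | (4R)-limonene 1,2-oxide, (4R)-1-methyl-4-(prop-1-en-2-yl)-7-oxabicyclo[4.1.0]heptane, cis/trans mixture | CC12OC1C[C@@H](CC2)C(C)=C | starting material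
2 | (4R)-1-methyl-4-(prop-1-en-2-yl)cyclohexane-1,2-diol (limonene-1,2-diol) | CC1(O)CC[C@H](CC1O)C(C)=C | intermediate (not isolated)
3 | (3R)-6-oxo-3-(prop-1-en-2-yl)heptanal | CC(=O)CC[C@H](CC=O)C(C)=C | intermediate
4 | (3R)-6-oxo-3-(prop-1-en-2-yl)heptanoic acid | CC(=O)CC[C@H](CC(=O)O)C(C)=C | intermediate
5 | (3R)-6-methyl-3-(prop-1-en-2-yl)hept-6-enoic acid | C=C(C)CC[C@H](CC(=O)O)C(C)=C | intermediate
6 | 2-thioxopyridin-1(2H)-yl (3R)-6-methyl-3-(prop-1-en-2-yl)hept-6-enoate (Barton ester) | C=C(C)CC[C@H](CC(=O)On1ccccc1=S)C(C)=C | intermediate (not isolated)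
7 | (3S)-3-(iodomethyl)-2,6-dimethylhepta-1,6-diene | C=C(C)CC[C@H](CI)C(C)=C | intermediate
8 | 2,4,6-trihydroxyacetophenone | CC(=O)c1c(O)cc(O)cc1O | starting material
9 | 1-[2,4-bis(tert-butyldimethylsilyloxy)-6-hydroxyphenyl]ethanone | CC(=O)c1c(O)cc(O[Si](C)(C)C(C)(C)C)cc1O[Si](C)(C)C(C)(C)C | intermediate
10 | 1-[4,6-bis(tert-butyldimethylsilyloxy)-2-hydroxy-3-iodophenyl]ethanone | CC(=O)c1c(O)c(I)c(O[Si](C)(C)C(C)(C)C)cc1O[Si](C)(C)C(C)(C)C | intermediate
11 | [4-(tert-butyldimethylsilyloxy)phenyl]methanol | OCc1ccc(O[Si](C)(C)C(C)(C)C)cc1 | starting material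
12 | 1-[4,6-bis(tert-butyldimethylsilyloxy)-3-iodo-2-{[4-(tert-butyldimethylsilyloxy)phenyl]methoxy}phenyl]ethanone | CC(=O)c1c(OCc2ccc(O[Si](C)(C)C(C)(C)C)cc2)c(I)c(O[Si](C)(C)C(C)(C)C)cc1O[Si](C)(C)C(C)(C)C | intermediate
13 | [(2S)-5-methyl-2-(prop-1-en-2-yl)hex-5-en-1-yl]zinc iodide | C=C(C)CC[C@H](C[Zn]I)C(C)=C | intermediate (not isolated)
14 | 1-[4,6-bis(tert-butyldimethylsilyloxy)-3-[(2R)-5-methyl-2-(prop-1-en-2-yl)hex-5-en-1-yl]-2-{[4-(tert-butyldimethylsilyloxy)phenyl]methoxy}phenyl]ethanone | C=C(C)CC[C@H](Cc1c(OCc2ccc(O[Si](C)(C)C(C)(C)C)cc2)c(C(C)=O)c(O[Si](C)(C)C(C)(C)C)cc1O[Si](C)(C)C(C)(C)C)C(C)=C | intermediate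
15 | 4,4,4-trifluoro-1-[aryl of 14]butane-1,3-dione (trifluoroacetyl diketone) | C=C(C)CC[C@H](Cc1c(OCc2ccc(O[Si](C)(C)C(C)(C)C)cc2)c(C(=O)CC(=O)C(F)(F)F)c(O[Si](C)(C)C(C)(C)C)cc1O[Si](C)(C)C(C)(C)C)C(C)=C | intermediate (not isolated)
16 | 2-diazo-1-[4,6-bis(tert-butyldimethylsilyloxy)-3-[(2R)-5-methyl-2-(prop-1-en-2-yl)hex-5-en-1-yl]-2-{[4-(tert-butyldimethylsilyloxy)phenyl]methoxy}phenyl]ethanone | C=C(C)CC[C@H](Cc1c(OCc2ccc(O[Si](C)(C)C(C)(C)C)cc2)c(C(=O)C=[N+]=[N-])c(O[Si](C)(C)C(C)(C)C)cc1O[Si](C)(C)C(C)(C)C)C(C)=C | intermediate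
17 | (2S)-5,7-bis(tert-butyldimethylsilyloxy)-2-[4-(tert-butyldimethylsilyloxy)phenyl]-8-[(2R)-5-methyl-2-(prop-1-en-2-yl)hex-5-en-1-yl]chroman-4-one | C=C(C)CC[C@H](Cc1c(O[Si](C)(C)C(C)(C)C)cc(O[Si](C)(C)C(C)(C)C)c2c1O[C@H](c1ccc(O[Si](C)(C)C(C)(C)C)cc1)CC2=O)C(C)=C | intermediate
18 | remangiflavanone A, (2S)-5,7-dihydroxy-2-(4-hydroxyphenyl)-8-[(2R)-5-methyl-2-(prop-1-en-2-yl)hex-5-en-1-yl]chroman-4-one | C=C(C)CC[C@H](Cc1c(O)cc(O)c2c1O[C@H](c1ccc(O)cc1)CC2=O)C(C)=C | target

**Totals**
Total step count: 11. Longest linear sequence: 8 steps (steps 1–4 and 8–11, from 1); the ring A branch (steps 5–7) joins at step 8.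

**Steps most likely to fail**

Step 10. The ether oxygen O1 may attack the rhodium carbene faster than the C–H bond does, and a [1,2]-benzyl shift of the oxonium ylide would then contract the ring; the catalyst may also discriminate the two diastereotopic benzylic hydrogens poorly. The fallback sets out from 10 and returns at 17, and it sets C2 by aryl transfer to a chromone instead. Condensation of 10 with DMF dimethyl acetal should give the enaminone (E)-1-[4,6-bis(tert-butyldimethylsilyloxy)-2-hydroxy-3-iodophenyl]-3-(dimethylamino)prop-2-en-1-one F1. Cyclisation with TsOH (cat.) in toluene and loss of dimethylamine should give 5,7-bis(tert-butyldimethylsilyloxy)-8-iodo-4H-chromen-4-one F2. Negishi coupling of F2 with 13 under the conditions of step 8 should give 5,7-bis(tert-butyldimethylsilyloxy)-8-[(2R)-5-methyl-2-(prop-1-en-2-yl)hex-5-en-1-yl]-4H-chromen-4-one F3. Rhodium-catalysed asymmetric conjugate addition (Hayashi–Miyaura) of [4-(tert-butyldimethylsilyloxy)phenyl]boronic acid to F3, with [Rh(OH)(cod)]2 and the antipode of a chiral diene or bisphosphine ligand that delivers the aryl group to the face giving 2S, should give 17.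

Step 8. Oxidative addition and transmetalation at an aryl iodide flanked by two ortho oxygen substituents, one of them the large benzyl ether, may be slow enough for protodezincation or β-hydride elimination of the alkyl group to take over. The fallback sets out from 10 (with 13) and returns at 14, and it inverts the order of coupling and etherification so that the coupling partner carries only the small hydrogen-bonded hydroxyl. Negishi coupling of unprotected 10 with slow addition of excess 13 (Pd(OAc)2, SPhos, THF) should give 1-[4,6-bis(tert-butyldimethylsilyloxy)-2-hydroxy-3-[(2R)-5-methyl-2-(prop-1-en-2-yl)hex-5-en-1-yl]phenyl]ethanone F4. Mitsunobu etherification of F4 with 11 (PPh3, DIAD, THF) should then give 14.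

Step 4. The primary radical may cyclise onto a 1,1-disubstituted alkene (5-exo, 6-endo, or 3-exo with 1,2-vinyl shift) before iodine transfer, which would scramble the skeleton and the stereocentre. The fallback sets out from 5 and returns at 7 by a polar one-carbon degradation. α-Hydroxylation of the dianion of 5 (LiN(iPr)2, THF, then O2 and P(OEt)3) should give (3S)-2-hydroxy-6-methyl-3-(prop-1-en-2-yl)hept-6-enoic acid F5 as a mixture of C2 epimers. Oxidative decarboxylation with Pb(OAc)4 in benzene should give (2S)-5-methyl-2-(prop-1-en-2-yl)hex-5-enal F6. Immediate reduction with NaBH4 in MeOH at −20 °C, before the aldehyde can epimerise, should give (2S)-5-methyl-2-(prop-1-en-2-yl)hex-5-en-1-ol F7. Treatment of F7 with I2, PPh3 and imidazole (Appel reaction) should give 7.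

**Further compounds**
F1 | step 10 | (E)-1-[4,6-bis(tert-butyldimethylsilyloxy)-2-hydroxy-3-iodophenyl]-3-(dimethylamino)prop-2-en-1-one | CN(C)/C=C/C(=O)c1c(O)c(I)c(O[Si](C)(C)C(C)(C)C)cc1O[Si](C)(C)C(C)(C)C
F2 | step 10 | 5,7-bis(tert-butyldimethylsilyloxy)-8-iodo-4H-chromen-4-one | O=c1ccoc2c(I)c(O[Si](C)(C)C(C)(C)C)cc(O[Si](C)(C)C(C)(C)C)c12
F3 | step 10 | 5,7-bis(tert-butyldimethylsilyloxy)-8-[(2R)-5-methyl-2-(prop-1-en-2-yl)hex-5-en-1-yl]-4H-chromen-4-one | C=C(C)CC[C@H](Cc1c(O[Si](C)(C)C(C)(C)C)cc(O[Si](C)(C)C(C)(C)C)c2c1occc2=O)C(C)=C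
F4 | step 8 | 1-[4,6-bis(tert-butyldimethylsilyloxy)-2-hydroxy-3-[(2R)-5-methyl-2-(prop-1-en-2-yl)hex-5-en-1-yl]phenyl]ethanone | C=C(C)CC[C@H](Cc1c(O)c(C(C)=O)c(O[Si](C)(C)C(C)(C)C)cc1O[Si](C)(C)C(C)(C)C)C(C)=C
F5 | step 4 | (3S)-2-hydroxy-6-methyl-3-(prop-1-en-2-yl)hept-6-enoic acid (both C2 epimers) | C=C(C)CC[C@H](C(O)C(=O)O)C(C)=C
F6 | step 4 | (2S)-5-methyl-2-(prop-1-en-2-yl)hex-5-enal | C=C(C)CC[C@H](C=O)C(C)=C
F7 | step 4 | (2S)-5-methyl-2-(prop-1-en-2-yl)hex-5-en-1-ol | C=C(C)CC[C@H](CO)C(C)=C
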